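An equilibrium ratio [isomer of the product]/[target] of 0.97 puts the share of target in the pair, at rest, at 50.8%, the floor of the quantity asked for here.

| flask | starting material | catalyst | time | remark |
|---|---|---|---|---|
| green | 0.50 M | 2 mol% | 30 min | a closed flask charged with all of it at once and left for 30 min |
| violet | 0.50 M (fed, over 30.0 min) | 2 mol% | 30 min | all but starting material at the start; starting material goes in evenly over 30.0 min, the run ends at 30 min |
| teal | 0.50 M | 2 mol% |  | a single well-mixed tank run continuously and read at steady state, 30 min in it on average |
| ochre | 0.50 M | 2 mol% | 30 min | plug flow through a tube for 30 min, no back-mixing |

    starting material ⇌ target (K1 = 2.4, k1 = 0.00906 min⁻¹)
    target + catalyst ⇌ isomer of the product + catalyst, rate k2*[catalyst]*[target] forward; the back reaction follows from the equilibrium constant (K2 = 0.97, k2 = 1.75 L mol⁻¹ min⁻¹)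

- the set-up with the highest share of target in all that became target or isomer of the product, at the outlet or at the end ("none" if the first two lie within 2 percentage points) (green / violet / teal / ochre / none)
- share of target in all that became target or isomer of the product, at the outlet or at the end, green
- share of target in all that became target or isomer of the product, at the outlet or at the end, violet
- share of target in all that became target or isomer of the product, at the outlet or at the end, teal
- share of target in all that became target or isomer of the product, at the outlet or at the end, ochre

- the stated concentrations are those of everything mixed, before any reaction; amounts are the same in each set-up
- the feed brings no volume worth counting
- run time (green): 30 min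

Take the rates first. A fresh portion of target turns into isomer of the product at k2[catalyst] = 0.0175 min⁻¹, pseudo-first-order with the catalyst constant. The back step then slows the net loss: the excess of the share over the floor shrinks at 0.0355 min⁻¹, twice the forward constant. Call the time in which that excess falls by one logarithmic decade the decade time, 64.7 min.

A portion present for the whole 30 min has aged 0.464 decades, so its net loss has fallen to 0.345 of its starting rate. In green, counting its forward direction alone, the rate of the first step keeps a higher fraction of its start over that time, 0.762. I therefore take green's supply of target as roughly even and its mean age as half the run, which is 0.232 decades and gives a share of 79.7%. Ochre, without back-mixing, runs on the same clock and gets the same figure. In violet the supply rises with the dose, so I take the mean age as a third of the run, giving 85.3%. In teal the ages spread exponentially, the excess keeps a factor of 1/(1 + rate × time), and the share is 74.6%.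

The forecast names violet, with 80.1% for green and 80.1% for ochre, 86% for violet, both higher than mine, and 74.6% for teal, level with mine, holding that feeding “gives the material the shortest average time exposed to isomerisation”. The simulation gives violet, with 80.1% for green, 86.0% for violet, 74.6% for teal and 80.1% for ochre, so my green and violet figures lie 0.40 percentage points and 0.70 points below it.

Violet has not come to rest at 30 min: 88.0% of its charge is still starting material, and its share stands 35 points above the floor. From there to 300 min lie 4.17 decades, which by my reckoning take the excess of the target already formed at 30 min, with none formed later, down to 0.0024 points. Yet the violet share at ten times the time is 51.9%, still 1.1 points above the floor.

(The constants used here come from no measurement; no experiment stands behind them.)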